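Readings and results stem from a simulated flask for substances that don't exist, noise included.

No constant of this flask stands among the charges and readings, so the reckoning starts from a ratio read off them, the clock ratio: the time one run needs to reach a given product, over the time another needs to reach the same product.

| flask | starting material | reagent | free catalyst | time |
|---|---|---|---|---|
| teal | 300 mM | 900 mM | 24.0 mM |  |
| red | 180 mM | 780 mM | 24.0 mM |  |
| green | 300 mM | 1400 mM | 24.0 mM |  |
| amber | 300 mM | 900 mM | 12.0 mM |  |
| blue | 300 mM | 900 mM | 6.90 mM | 8.0 min |

| run | time / min | [product] / mM |
|---|---|---|
| teal run | 0.46 | 21 |
| teal run | 1.4 | 52 |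
| teal run | 2.6 | 90 |
| teal run | 4.2 | 144 |
| teal run | 6.0 | 177 |
| teal run | 8.0 | 211 |
| red run | 0.46 | 13 |
| red run | 1.4 | 38 |
| red run | 2.6 | 61 |
| red run | 4.2 | 87 |
| red run | 6.0 | 112 |
| red run | 8.0 | 133 |
| green run | 0.46 | 13 |
| green run | 1.4 | 47 |
| green run | 2.6 | 87 |
| green run | 4.2 | 140 |
| green run | 6.0 | 174 |
| green run | 8.0 | 229 |
| amber run | 0.46 | 6 |
| amber run | 1.4 | 18 |
| amber run | 2.6 | 36 |
| amber run | 4.2 | 52 |
| amber run | 6.0 | 67 |
| amber run | 8.0 | 95 |

(standard deviation of a reading: 4 mM)

- Overall: starting material + reagent -> product, with free catalyst as catalyst.
- Constant volume, constant temperature.
- Readings of a species count what is bound in complexes too.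
- An order is taken over about fifteen percent of the charge, up and down.

- the exponent of [reagent] in the starting rate at the charge of the teal run (at the point where two percent of the starting material have become product)
- the exponent of [starting material] in the starting rate at the charge of the teal run (at the point where two percent of the starting material have become product) (one fixed amount of product, the same in the runs compared)
- the red run starts with 120 mM less of starting material and of reagent than the teal run, and with no product. Compared where both hold the same amount of starting material, once fifteen percent of what the red run was charged with has turned into product, is the red run faster, slower or alike (within a tenth)?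
- product in the blue run at 8.0 min, as a share of the starting material charged

The teal and amber runs carry the same starting material and reagent, so at equal product their mixtures differ in the catalyst charge, and the ratio of times is taken as the inverse ratio of rates. The teal run holds 52 mM at 1.4 min, and the amber run holds 52 mM at 4.2 min. That pair of readings gives a clock ratio of 3.00, larger than the ratio of the catalyst charges, teal over amber. Suppose rate follows working catalyst and each flask loses one fixed amount of its charge. That amount, the catalyst toll z, is the clock ratio times the amber charge, less the teal charge, over the clock ratio less one: 6.00 mM.

The blue run then keeps 0.900 mM working, against 18.0 mM in the teal run, so its clock runs 20.0 times slower. Its 8.0 min equal 0.400 min of teal time, earlier than the first teal reading. The average teal slope to the second reading is 37.1 mM min⁻¹, so the blue curve starts at 1.86 mM min⁻¹. On this reckoning it shows no knee and climbs almost straight to 14.9 mM, or 4.97% of the charge, far below the 300 mM of starting material, the limiting reagent. The soft spot is the small difference behind the working catalyst. The near-equal pair 90 mM at 2.6 min and 95 mM at 8.0 min gives a clock ratio of 3.08 and a toll of 6.22 mM, which lowers the blue share to 3.78%.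

The forecast gives a reagent order of 0, a starting-material order of 0.55 and the red run alike, and, from “Halving catalyst cuts the rate about 2.9-fold”, puts the blue run at 12%, higher than the reckoning here.

The flask gives a reagent order of 0.028, a starting-material order of 0.68, the red run alike, and the blue run at 4.94%.

    free catalyst + starting material → catalyst-substrate complex (13.86 L mol⁻¹ min⁻¹)
    catalyst-substrate complex + reagent → product + free catalyst (89.40 L mol⁻¹ min⁻¹)
    2 starting material ⇌ idle substrate dimer, settled at all times (2.590 L mol⁻¹)
    free catalyst + impurity → spent catalyst

The impurity takes free catalyst at once, and that step holds the blue run down to 4.94%. A blue run without that step puts the toll to use again. In that run the 6.90 mM of free catalyst works in full, so its 8.0 min equal 3.07 min of teal time. The teal readings, 90 mM at 2.6 min and 144 mM at 4.2 min, interpolate there to 106 mM, which is 35.2% of the charge, and the blue run without that step reaches 35.0%.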